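Alder is the flask in question. It has the charge of blue, but the substrate enters at a steady rate over 15.0 h, and work-up comes at 30 h.

common to all: free catalyst 1.9 mol%; second catalyst 0.5 mol%
- blue: substrate 0.050 M; reagent 2 equiv; run made earlier
- ochre: substrate 0.050 M; reagent 1 equiv; run made earlier
- violet: substrate 0.050 M; reagent 4 equiv; run made earlier
- grey: substrate 0.075 M; reagent 2 equiv; run made earlier
- larch: substrate 0.050 M; reagent 2.00 equiv; a tube with plug flow, the mixed feed as stated, residence time 30 h; time 30 h
- maple: substrate 0.050 M; reagent 2.00 equiv; a single well-mixed tank run continuously and read at steady state, 30 h in it on average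
- ash: substrate 0.050 M; reagent 2.00 equiv; everything together in a closed stirred flask, run for 30 h; time 30 h
- alder: substrate 0.050 M (fed, over 15.0 h); reagent 2.00 equiv; a stirred flask in which substrate is dosed at a steady rate over 15.0 h without added volume, worked up at 30 h; time 30 h

| run | time / h | open intermediate / % | product / % |
|---|---|---|---|
| blue | 6.00 | 28.5 | 6.0 |
| blue | 12.0 | 40.2 | 15.3 |
| blue | 20.0 | 40.5 | 28.8 |
| blue | 25.0 | 37.8 | 37.8 |
| blue | 30.0 | 37.4 | 44.4 |
| ochre | 8.00 | 37.4 | 6.9 |
| ochre | 15.0 | 48.5 | 12.7 |
| ochre | 20.0 | 51.9 | 22.2 |
| ochre | 30.0 | 50.5 | 30.6 |
| ochre | 40.0 | 48.2 | 43.1 |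
| violet | 3.00 | 17.0 | 2.6 |
| violet | 5.00 | 23.8 | 4.3 |
| violet | 10.0 | 35.6 | 15.2 |
| violet | 20.0 | 35.1 | 35.9 |
| violet | 40.0 | 20.1 | 67.8 |
| grey | 8.00 | 39.5 | 15.4 |
| grey | 15.0 | 36.7 | 34.7 |
| grey | 20.0 | 32.2 | 44.3 |
| grey | 30.0 | 22.7 | 63.4 |
| grey | 40.0 | 12.1 | 77.3 |

(readings scatter by 1 percentage point)

- the stated concentrations are those of everything mixed, before any reaction; amounts are the same in each set-up
- the feed brings no volume worth counting
- the earlier runs were made in a closed, stirred flask
- a reading or a percentage of product counts all its forms, free or not

* the set-up with the highest amount of open intermediate at the outlet or at the end, in percent of the substrate put in ("none" if the first two lie within 2 percentage points) (larch / maple / ash / alder / none)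
* amount of open intermediate at the outlet or at the end, in percent of the substrate put in, larch
* amount of open intermediate at the outlet or at the end, in percent of the substrate put in, maple
* amount of open intermediate at the outlet or at the end, in percent of the substrate put in, ash
* amount of open intermediate at the outlet or at the end, in percent of the substrate put in, alder

In alder, each dosed portion of substrate starts its own clock. At work-up the ages run from 15.0 h for the last portion to 30 h for the first. The midpoint of those ages is the mean age of the substrate, its mean residence time: 22.5 h. The rule is to read the blue table at the mean age.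

Blue reads 40.5 % open intermediate at 20.0 h and 37.8 % at 25.0 h, so the mean age reads 39.1 %. The error of the rule comes next. The youngest age lies between the blue readings 40.2 % and 40.5 %, about 40.4 %. The oldest age reads 37.4 %. The mean of these ends is 38.9 %, which differs from the mean-age reading by 0.27 percentage points, less than the scatter of 1 point. Over this window, the reading at the mean age can stand in for the mean of the curve.

Ash and larch each have one age, 30 h, so the rule gives them the blue reading there, 37.4 %. This reckoning of mine puts alder ahead by 1.8 points, less than the margin of 2 points, so it leans to alder without clearing the margin. Maple has a mean age of 30 h, like ash, but its ages spread upward from zero, and blue reads 28.5 % at 6.00 h against 40.2 % at 12.0 h, so the rule gives no number for maple.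

The forecast goes further and names alder, since “dosing delays everything”. It gives 37.5 % for larch, 27.5 % for maple, 37.5 % for ash and 41 % for alder.

Alder ends at 39.3 %, against 36.5 % in ash and 36.5 % in larch, so alder stands highest, and its lead of 2.8 points over ash exceeds the margin.

    second catalyst + open intermediate ⇌ catalyst intermediate (K = 140 M⁻¹, k = 320 M⁻¹ h⁻¹)
    free catalyst + product ⇌ idle complex, settled at all times (K = 34.0 M⁻¹)
    reagent + catalyst intermediate → second catalyst + product (k = 110 M⁻¹ h⁻¹)
    substrate + free catalyst → free catalyst + open intermediate (k = 78.0 M⁻¹ h⁻¹)

Alder keeps 27.1 % substrate beside 33.4 % product. Its mean age of 22.5 h had read 39.1 % on blue. Maple has a mean age of 30 h, where blue reads 37.4 %, yet maple gives 24.0 %, lower by 13 points, and its product, idle complex counted, is 34.4 %.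

The runs are simulated for substances that don't exist.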